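**Retrosynthetic overview**
- Feature: the target is quercetin whose ring A carries extra methoxyls on C6 and C8 and a methyl on O7. C6–H and C8–H are the only nucleophilic C–H sites of that phloroglucinol-type ring, so both new C–O bonds are traced back to C–Br bonds.
- Last disconnection: the 3-OH and the ring B catechol are unmasked together by hydrogenolysis of a 3-O-benzyl ether and a diphenylmethylene ketal.
- Key disconnection: C6–OMe and C8–OMe are made in one operation by copper-catalysed methanolysis (NaOMe, CuBr) of the 6,8-dibromo flavonol.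
- The dibromide comes from quercetin by catechol ketalisation, 7-O-methylation, 3-O-benzylation and twofold bromination of ring A.
- Ring order: rings A, C and B arrive intact with quercetin; the only ring made is the temporary 1,3-dioxole of the ketal (step 1), opened again in step 6.

Key step: step 5

Remark on the chemistry: quercetin is used anhydrous (the dihydrate is dried first). The order in which C6 and C8 react in steps 4 and 5 is assumed (C6 first in the bromination, C8 first in the methanolysis); either order converges on the same product.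

**Step 1**
Reactants: 1 quercetin; 2 dichlorodiphenylmethane
Product: 3 2-(2,2-diphenyl-1,3-benzodioxol-5-yl)-3,5,7-trihydroxychromen-4-one (3',4'-O-diphenylmethylene quercetin)
Conditions: Ph2CCl2 (1.5 equiv), Ph2O, 175 °C, 30 min; then petroleum ether
Reagents that add atoms: dichlorodiphenylmethane (compound 2), ClC(Cl)(c1ccccc1)c1ccccc1
Why: Thermal ketalisation by twofold nucleophilic substitution of the gem-dichloride closes a five-membered dioxole that only the two adjacent ring B hydroxyls can form, so the 3-, 5- and 7-hydroxyls stay free while HCl escapes as gas.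

**Step 2**
Reactants: 3 2-(2,2-diphenyl-1,3-benzodioxol-5-yl)-3,5,7-trihydroxychromen-4-one
Product: 4 2-(2,2-diphenyl-1,3-benzodioxol-5-yl)-3,5-dihydroxy-7-methoxychromen-4-one
Conditions: MeI (1.05 equiv), K2CO3 (1.1 equiv), DMF, 0 °C to rt
Reagents that add atoms: iodomethane, CI
Why: Williamson ether synthesis under acidity control: the 7-OH, a vinylogous carboxylic acid conjugated to the C4 carbonyl, is the most acidic hydroxyl and is ionised first by one equivalent of weak base, whereas the 3- and 5-hydroxyls are held in hydrogen bonds to the C4 carbonyl.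

**Step 3**
Reactants: 4 2-(2,2-diphenyl-1,3-benzodioxol-5-yl)-3,5-dihydroxy-7-methoxychromen-4-one
Product: 5 3-benzyloxy-2-(2,2-diphenyl-1,3-benzodioxol-5-yl)-5-hydroxy-7-methoxychromen-4-one
Conditions: BnBr (1.2 equiv), K2CO3 (1.5 equiv), DMF, rt
Reagents that add atoms: benzyl bromide, BrCc1ccccc1
Why: Williamson ether synthesis: of the two remaining hydroxyls the 3-enol is the more acidic and accessible and is benzylated at room temperature, while the 5-OH stays locked in its six-membered hydrogen-bonded chelate with the C4 carbonyl and is alkylated only under forcing conditions.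

**Step 4**
Reactants: 5 3-benzyloxy-2-(2,2-diphenyl-1,3-benzodioxol-5-yl)-5-hydroxy-7-methoxychromen-4-one
Product: 7 3-benzyloxy-6,8-dibromo-2-(2,2-diphenyl-1,3-benzodioxol-5-yl)-5-hydroxy-7-methoxychromen-4-one, via 6-bromo monobromide 6 (not isolated)
Conditions: NBS (2.1 equiv), DMF, 0 °C to rt, dark
Reagents that add atoms: N-bromosuccinimide, O=C1CCC(=O)N1Br
Why: Electrophilic aromatic bromination: C6 and C8 are the only C–H sites of ring A, each ortho or para to the free 5-OH and flanked by two oxygen-bearing carbons, so two equivalents of NBS should brominate both (C6, ortho to the phenol, expected first) before ring B, which is deactivated by conjugation to the pyranone, or the benzylic CH2, which needs radical conditions, can react.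

**Step 5**
Reactants: 7 3-benzyloxy-6,8-dibromo-2-(2,2-diphenyl-1,3-benzodioxol-5-yl)-5-hydroxy-7-methoxychromen-4-one; 8 sodium methoxide
Product: 10 3-benzyloxy-2-(2,2-diphenyl-1,3-benzodioxol-5-yl)-5-hydroxy-6,7,8-trimethoxychromen-4-one, via 6-bromo-8-methoxy intermediate 9 (not isolated)
Conditions: NaOMe (10 equiv, 25% in MeOH), CuBr (40 mol%), DMF, 110 °C, Ar; then aq. HCl
Reagents that add atoms: sodium methoxide (compound 8), C[O-].[Na+]
Why: Methoxide first deprotonates the chelated 5-OH and converts CuBr into a methoxycuprate of monovalent copper; this adds oxidatively into each aryl C–Br bond to give an aryl trivalent-copper methoxide, and reductive elimination forms the C8–OMe and C6–OMe bonds in turn, the C8 bromide (not flanked by the phenoxide oxygen) probably reacting first. The reaction is the Ullmann ether synthesis in its copper-catalysed methanolysis form, established for ortho-bromophenols and for 6- and 8-bromoflavones. No ring is closed and no stereocentre is created; two C–O bonds are made on ring A in one operation. The step needs substitution to win over hydrodebromination at both positions and the pyranone to survive methoxide: a large excess of concentrated NaOMe in DMF under strict exclusion of oxygen favours substitution, and the 5-phenoxide makes the chromone an anion that resists nucleophilic attack at C2. Site selectivity is not at issue because the bromines were placed on C6 and C8 in step 4, and the 3-O-benzyl ether and the ketal are inert to base.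

**Step 6**
Reactants: 10 3-benzyloxy-2-(2,2-diphenyl-1,3-benzodioxol-5-yl)-5-hydroxy-6,7,8-trimethoxychromen-4-one
Product: 12 3,5,3',4'-tetrahydroxy-6,7,8-trimethoxyflavone, via 3-hydroxy ketal 11 (not isolated)
Conditions: H2 (1 atm), Pd(OH)2/C (20 wt%), THF/MeOH 1:1, rt
Reagents that add atoms: none
Why: Catalytic hydrogenolysis cleaves the benzylic C–O bond of the 3-O-benzyl ether (giving toluene) and then both benzhydrylic C–O bonds of the diphenylmethylene ketal (giving diphenylmethane), while the aryl methyl ethers and the tetrasubstituted C2–C3 double bond of the flavonol should not be reduced at 1 atm and room temperature.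

**Compound list**
1 | quercetin | O=c1c(O)c(-c2ccc(O)c(O)c2)oc2cc(O)cc(O)c12 | starting material
2 | dichlorodiphenylmethane | ClC(Cl)(c1ccccc1)c1ccccc1 | starting material
3 | 2-(2,2-diphenyl-1,3-benzodioxol-5-yl)-3,5,7-trihydroxychromen-4-one | O=c1c(O)c(-c2ccc3OC(c4ccccc4)(c4ccccc4)Oc3c2)oc2cc(O)cc(O)c12 | intermediate
4 | 2-(2,2-diphenyl-1,3-benzodioxol-5-yl)-3,5-dihydroxy-7-methoxychromen-4-one | COc1cc(O)c2c(=O)c(O)c(-c3ccc4OC(c5ccccc5)(c5ccccc5)Oc4c3)oc2c1 | intermediate
5 | 3-benzyloxy-2-(2,2-diphenyl-1,3-benzodioxol-5-yl)-5-hydroxy-7-methoxychromen-4-one | COc1cc(O)c2c(=O)c(OCc3ccccc3)c(-c3ccc4OC(c5ccccc5)(c5ccccc5)Oc4c3)oc2c1 | intermediate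
6 | 3-benzyloxy-6-bromo-2-(2,2-diphenyl-1,3-benzodioxol-5-yl)-5-hydroxy-7-methoxychromen-4-one (forms in step 4, not isolated) | COc1c(Br)c(O)c2c(=O)c(OCc3ccccc3)c(-c3ccc4OC(c5ccccc5)(c5ccccc5)Oc4c3)oc2c1 | intermediate
7 | 3-benzyloxy-6,8-dibromo-2-(2,2-diphenyl-1,3-benzodioxol-5-yl)-5-hydroxy-7-methoxychromen-4-one | COc1c(Br)c(O)c2c(=O)c(OCc3ccccc3)c(-c3ccc4OC(c5ccccc5)(c5ccccc5)Oc4c3)oc2c1Br | intermediate
8 | sodium methoxide | C[O-].[Na+] | starting material
9 | 3-benzyloxy-6-bromo-2-(2,2-diphenyl-1,3-benzodioxol-5-yl)-5-hydroxy-7,8-dimethoxychromen-4-one (forms in step 5, not isolated) | COc1c(Br)c(O)c2c(=O)c(OCc3ccccc3)c(-c3ccc4OC(c5ccccc5)(c5ccccc5)Oc4c3)oc2c1OC | intermediate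
10 | 3-benzyloxy-2-(2,2-diphenyl-1,3-benzodioxol-5-yl)-5-hydroxy-6,7,8-trimethoxychromen-4-one | COc1c(OC)c(O)c2c(=O)c(OCc3ccccc3)c(-c3ccc4OC(c5ccccc5)(c5ccccc5)Oc4c3)oc2c1OC | intermediate
11 | 2-(2,2-diphenyl-1,3-benzodioxol-5-yl)-3,5-dihydroxy-6,7,8-trimethoxychromen-4-one (forms in step 6, not isolated) | COc1c(OC)c(O)c2c(=O)c(O)c(-c3ccc4OC(c5ccccc5)(c5ccccc5)Oc4c3)oc2c1OC | intermediate
12 | 3,5,3',4'-tetrahydroxy-6,7,8-trimethoxyflavone [2-(3,4-dihydroxyphenyl)-3,5-dihydroxy-6,7,8-trimethoxychromen-4-one] | COc1c(OC)c(O)c2c(=O)c(O)c(-c3ccc(O)c(O)c3)oc2c1OC | target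

**Step count**
Total step count: 6. Longest linear sequence: 6 steps (quercetin 1 to target 12).

**Steps most likely to fail**

1. Step 5 (twofold methanolysis). What may go wrong is hydrodebromination competing with substitution at one or both positions, stalling after the first substitution because the substrate reacts as an electron-rich phenoxide that also binds copper, or methoxide-induced opening of the pyranone ring. The fallback sets out from dibromide 7 and comes back to the route at target 12. The 5-hydroxyl would first be benzylated (BnBr, K2CO3, DMF, 60 °C) to give 3,5-bis(benzyloxy)-6,8-dibromo-2-(2,2-diphenyl-1,3-benzodioxol-5-yl)-7-methoxychromen-4-one F1, so that no phenoxide is present. Both C–Br bonds would then be converted by a palladium-catalysed C–O cross-coupling with methanol (Buchwald–Hartwig etherification; [(allyl)PdCl]2, RockPhos, Cs2CO3, MeOH, toluene, 90 °C), which runs through zerovalent and divalent palladium and needs no strong alkoxide, to give 3,5-bis(benzyloxy)-2-(2,2-diphenyl-1,3-benzodioxol-5-yl)-6,7,8-trimethoxychromen-4-one F2. The hydrogenolysis conditions of step 6 would then remove both benzyl ethers and the ketal to reach 12.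

2. Step 2 (7-O-methylation). What may go wrong is loss of site selectivity in the alkylation, with the 3-hydroxyl methylated alongside or after the 7-hydroxyl. The fallback sets out from ketal 3 and comes back at 4; it replaces selective alkylation by selective exchange of an acetate. Peracetylation (Ac2O, pyridine, rt) would give 2-(2,2-diphenyl-1,3-benzodioxol-5-yl)-4-oxochromene-3,5,7-triyl triacetate F3. Heating F3 with MeI and K2CO3 in dry acetone should exchange only the 7-acetoxyl for methoxyl, because the 7-phenoxide is the best leaving group and is methylated as it is released, giving 2-(2,2-diphenyl-1,3-benzodioxol-5-yl)-7-methoxy-4-oxochromene-3,5-diyl diacetate F4. Mild methanolysis (catalytic K2CO3, MeOH/THF, rt) would then remove the two remaining acetates to give 4.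

3. Step 6 (global hydrogenolysis). What may go wrong is incomplete cleavage of the hindered diphenylmethylene ketal, for example through catalyst poisoning by traces of copper or bromide carried over, or over-reduction of the C2–C3 double bond if the reaction is forced. The fallback sets out from 10 and comes back at 12; it removes the ketal by hydrolysis instead of reduction. Heating 10 in AcOH/H2O 4:1 at reflux should hydrolyse the ketal, releasing benzophenone, to give 3-benzyloxy-2-(3,4-dihydroxyphenyl)-5-hydroxy-6,7,8-trimethoxychromen-4-one F5. The remaining 3-O-benzyl ether, the easier group to hydrogenolyse, would then be removed by a short hydrogenolysis (H2, 10% Pd/C, EtOAc/MeOH, rt) to give 12.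

**Further compounds**
F1 | step 5 | 3,5-bis(benzyloxy)-6,8-dibromo-2-(2,2-diphenyl-1,3-benzodioxol-5-yl)-7-methoxychromen-4-one | COc1c(Br)c(OCc2ccccc2)c2c(=O)c(OCc3ccccc3)c(-c3ccc4OC(c5ccccc5)(c5ccccc5)Oc4c3)oc2c1Br
F2 | step 5 | 3,5-bis(benzyloxy)-2-(2,2-diphenyl-1,3-benzodioxol-5-yl)-6,7,8-trimethoxychromen-4-one | COc1c(OC)c(OCc2ccccc2)c2c(=O)c(OCc3ccccc3)c(-c3ccc4OC(c5ccccc5)(c5ccccc5)Oc4c3)oc2c1OC
F3 | step 2 | 2-(2,2-diphenyl-1,3-benzodioxol-5-yl)-4-oxochromene-3,5,7-triyl triacetate | CC(=O)Oc1cc(OC(C)=O)c2c(=O)c(OC(C)=O)c(-c3ccc4OC(c5ccccc5)(c5ccccc5)Oc4c3)oc2c1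
F4 | step 2 | 2-(2,2-diphenyl-1,3-benzodioxol-5-yl)-7-methoxy-4-oxochromene-3,5-diyl diacetate | COc1cc(OC(C)=O)c2c(=O)c(OC(C)=O)c(-c3ccc4OC(c5ccccc5)(c5ccccc5)Oc4c3)oc2c1
F5 | step 6 | 3-benzyloxy-2-(3,4-dihydroxyphenyl)-5-hydroxy-6,7,8-trimethoxychromen-4-one | COc1c(OC)c(O)c2c(=O)c(OCc3ccccc3)c(-c3ccc(O)c(O)c3)oc2c1OC
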